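Readings and results were computed for substances that don't exist, and the scatter is random.

In a one-step world each substrate goes straight to its own product and stays there, so the product excess could be read from what the two substrates lost. The question is whether this flask lives in that world.

| flask | left-handed substrate | right-handed substrate | coupling partner | free catalyst | added ligand | remark | time |
|---|---|---|---|---|---|---|---|
| midnight | 0.82 M | 0.82 M | 2 equiv | 0.22 mol% | 0.60 mM | run made earlier |  |
| winter | 0.82 M | 0.82 M | 2 equiv | 0.22 mol% | 0.90 mM | run made earlier |  |
| flask | 0.82 M | 0.82 M | 2.00 equiv | 0.22 mol% | 1.2 mM |  | 4.0 h |

- midnight (time / h: left-handed product / %, right-handed product / %, left-handed substrate / %): 1.33: 17, 18, 29; 2.50: 23, 24, 25; 4.00: 25, 26, 20; 5.00: 30, 29, 15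
- winter (time / h: left-handed product / %, right-handed product / %, left-handed substrate / %): 1.33: 15, 17, 30; 2.50: 23, 23, 24; 4.00: 27, 28, 18; 5.00: 29, 27, 16

(readings scatter by 1.5 percentage points)

- excess of left-handed product over right-handed product in the product at 12 min
- excess of left-handed product over right-handed product in the product at 4.0 h
- part of the left-handed substrate and right-handed substrate charged together that has reacted at 4.0 h

- free catalyst is single-handed; left-handed substrate and right-handed substrate are mirror images of each other, charged as a racemate, each of them at the stated concentration
- an excess is the difference of the two amounts in percent of their sum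
- an excess is below zero if the other one leads

Do the midnight and winter runs differ? Not beyond the scatter: at 4.00 h left-handed substrate reads 20% and 18%. I pool them and, as an extrapolation, carry them to the flask with 1.2 mM of added ligand.

Right-handed substrate is unread, so what then? I close the balance by subtraction, with catalyst charged at 0.22 mol%. In the pooled runs 38.0% of left-handed substrate's own charge remains and 56.0% of right-handed substrate's. That puts my reacted part for the flask at 53.0%.

And the preference? If both substrates fall first-order through the same catalyst, the catalyst's fate cancels in the ratio of logarithms. This gives the selectivity factor 1.67, read with scatter, and left-handed substrate is the faster. That factor is an average up to 4.00 h, not a reading of the start; assuming it holds from the first moment, I take an excess of 25.1% for fresh product.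

But the products read level! Yes. The substrates imply 17.0% by 4.00 h, while the pooled products show −1.89%, so left-handed product must be turning into right-handed product.

How fast? Go round once more. Products grew at 0.111 h⁻¹, and their pooled difference at 1.33 h is −1.5 percentage points. Taking the true difference to be one 1.5 points, I let making balance erasing, which needs a rate of 1.86 h⁻¹. A smaller difference means a faster rate. Putting that back, averaged over the first 12 min, gives me 20.9% for the early excess. With later growth of 0.0433 h⁻¹, the balance gives 1.10% at 4.0 h.

The forecast gave −4% (−25% to 12%), −1% and 59%, noting that “this value is weakly constrained”.

The flask gives 13.6%, 0.705% and 54.1%.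

    coupling partner + free catalyst → spent catalyst (k = 0.0240 L mol⁻¹ min⁻¹)
    free catalyst + right-handed substrate ⇌ catalyst intermediate B (K = 3.40 L mol⁻¹, k = 2500 L mol⁻¹ min⁻¹)
    free catalyst + added ligand ⇌ idle complex (K = 740 L mol⁻¹, k = 860 L mol⁻¹ min⁻¹)
    free catalyst + left-handed substrate ⇌ catalyst intermediate A (K = 3.70 L mol⁻¹, k = 57.0 L mol⁻¹ min⁻¹)
    left-handed product ⇌ right-handed product (k = 0.0150 min⁻¹)
    coupling partner + catalyst intermediate B → free catalyst + right-handed product (k = 3.40 L mol⁻¹ min⁻¹)
    coupling partner + catalyst intermediate A → free catalyst + left-handed product (k = 7.90 L mol⁻¹ min⁻¹)

The early excess lies 7.3 points below my reckoning. In this flask both coupling steps ran while catalyst intermediate A and catalyst intermediate B held 22.5% and 37.3% of the catalyst at 0.400 h, and the two products interconverted with a relaxation half-life of 0.385 h. By 4.00 h spent catalyst held 70.6% of the catalyst, with each product at 27.3%. Applied to this flask's remaining 37% of left-handed substrate, 1.67 gives 55.1% of right-handed substrate against a simulated 54%. In the neighbour with 0.37 mol% of free catalyst, 19% of left-handed substrate gives 37.0%, and that flask holds 38%.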